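Atom labels used throughout: the oxolane is O1–C2–C3–C4–C5; Ca is the carbinol carbon on C3 and carries aryl ring A; Cb is the carbinol carbon on C4 and carries aryl ring B.

Assumption on the chemistry: photoadduct 4 forms as a racemate. Compound 4 and everything after it are drawn in the enantiomeric series that leads to 18; the other half of the material leaves the route in step 3 as the diastereomeric pinanediol ester built on the mirror-image core.

## Analysis of the target

Target 18 is a monocyclic 3,4-disubstituted oxolane in which C3 and C4 each carry an aryl(hydroxy)methyl arm, and both aryl rings are 4-hydroxy-3-methoxyphenyl. It has four contiguous stereocentres: C3 (R) and C4 (R) place the two arms trans on the ring, Ca is S and Cb is R. The two halves have the same constitution, but the molecule has no C2 axis, because with C3 and C4 alike a symmetric compound would need Ca and Cb alike as well. Each carbinol therefore needs its own control element. The sensitive groups are the two free phenols and, above all, the two para-hydroxybenzylic alcohols, which ionise towards quinone-methide-type cations under acid, can epimerise, and are at risk under hydrogenolysis. The difficulty lies in fixing two exocyclic benzylic centres relative to a flexible five-membered ring, and in absolute terms, with little functionality for a catalyst to hold on to. The plan rests on the array O1–C5–C4–Cb–O: C5 can be read as a reduced acetal carbon, so O1, C2, C3, C4 and C5 are the five atoms of furan and Cb with its oxygen is an aldehyde C=O added across the furan C4=C5 bond. The remaining C2=C3 enol ether is then the entry point for the Ca arm.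

## Retrosynthetic reasoning

**18 from 17.** The last disconnection is a deprotection only: the two phenols and the Cb hydroxyl of 18 are silyl ethers in 17, and Ca–OH is already free. Fluoride at the end avoids acid and hydrogenolysis, the two conditions under which the para-hydroxybenzylic alcohols would suffer.

**17 from 16.** The Ca–O bond is traced to a Ca–B bond. A benzylic boronic ester is oxidised with retention, so the question of the Ca configuration moves to the carbon–boron stage, where a chiral diol on boron can answer it.

**16 from 11 and 14.** The bond between Ca and aryl ring A is cut. Forward, the aryl group of 14 (made from 13, the silyl ether of 12) adds to boron to give borate 15, then migrates from boron to Ca and displaces chloride with inversion. Cutting here lets ring A enter as a simple nucleophile and ties the configuration of Ca to that of the chloride in 11.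

**11 from 9.** The bond C3–Ca is cut: Ca is inserted as a one-carbon carbenoid into the C3–B bond of 9, by way of borate 10. This is the only C–C bond to C3 that must be made after the key step. The insertion keeps the configuration of C3, and the chiral diol selects the configuration of the new chloride-bearing Ca independently of Cb, which is what the unsymmetrical target asks for.

**9 from 7 via 8.** This is a protecting-group exchange. The aryl acetate of 7 cannot meet a carbenoid or a Grignard reagent and is replaced by a silyl ether. The acetate is wanted in the earlier steps, so the exchange sits between the last step that profits from it and the first that would destroy it.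

**7 from 6.** The C5 methylene and the Cb–O–Si group of 7 are recombined into an acetal: C5 gets back its bond to the Cb oxygen, which closes an oxetane. Forward, ionisation of the strained acetal and hydride capture at C5 must open the four-membered ring without ionising the benzylic Cb–O bond. The acetoxy-substituted ring B of 6 is the reason this is done before the protecting-group exchange.

**6 from 4.** The C3–B bond is cut back to the enol ether C2=C3 of 4, with catechol ester 5 as the first-formed boronate. Hydroboration has to place boron on C3 and on the face away from the oxetane, so that the later Ca arm is trans to Cb. Esterification with an enantiopure diol then serves twice: as the handle by which the two enantiomeric series of the bicyclic core are separated, and as the stereodirecting group for the insertion. Since 4 is racemic, this is where the absolute configuration is secured.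

**4 from 2 and 3.** The oxetane is cut across both bonds, Cb–C4 and O–C5. This [2+2] disconnection reveals furan 3, which supplies all five ring atoms, and aldehyde 2, which supplies Cb, its oxygen and ring B. Forward, the photocycloaddition must bond oxygen to the α-carbon and carbon to the β-carbon of one furan double bond and place the aryl group exo. In return it makes two bonds and three stereocentres in one step and leaves C2=C3 ready for the next.

**2 from 1.** The acetate is put on the phenol of 1 before irradiation.

## Alternatives that were turned down

**Alternative 1: asymmetric Baeyer–Villiger ring expansion.**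
- Disconnection: the O1–C5 bond of γ-butyrolactone A1 (C2 as carbonyl, C3 still unsubstituted) is traced to the 3-substituted cyclobutanone A2, which already carries the silylated Cb carbinol.
- Forward key step: H2O2 with Sc(OTf)3 and a chiral N,N′-dioxide ligand oxidises A2; the catalyst decides which of the two ring CH2 groups migrates to oxygen and so turns the prostereogenic ring carbon into C4.
- In favour: absolute configuration comes from a catalyst, with no photochemistry and no resolution. On this point it is stronger than the chosen route, which gives up half of the photoadduct in step 3.
- Against, for this target: Cb must be set beforehand by a separate asymmetric step, and the four-membered ketone has to be built first. A1 also still lacks the whole Ca arm. An aldol reaction of the lactone enolate would place it trans at C3 but gives no firm control at Ca. The C2 carbonyl must afterwards be taken down to CH2 next to two electron-rich benzylic oxygens. The benzyl ether calls for hydrogenolysis beside benzylic carbinols.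
- Comparison: the chosen route makes Cb, C4 and the ring oxidation pattern in one step from two commodity chemicals and sets Ca with a director of predictable sense; it pays with a resolution instead of a catalytic asymmetric step.

**Alternative 2: biomimetic oxidative dimerisation of ferulic acid.**
- Disconnection: C3–C4 and both benzylic C–O bonds, back to two molecules of ferulic acid A4.
- Forward key step: FeCl3 under O2 generates phenoxyl radicals that couple at the side-chain carbons next to the carboxyl groups; each carboxyl then adds to the quinone methide of the other half to give bislactone A3.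
- In favour: the entire carbon skeleton, the C3–C4 bond and both benzylic oxygens arise in one step without protecting groups. In step economy to the skeleton it is clearly stronger than the chosen route.
- Against, for this target: A3 has the symmetric relationship of the two benzylic centres, whereas the target is the unsymmetrical diastereomer. One of two equivalent benzylic carbinols would therefore have to be inverted. Selecting one is statistical, and substitution at an electron-rich benzylic centre tends to ionise and scramble. After reduction of the lactones, the ring must be closed between the two primary hydroxyls, while the benzylic ones prefer to cyclise through quinone methides to furofuran-type ethers. Radical coupling also gives regioisomeric dimers, and the product is racemic, so a resolution is needed here too.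
- Comparison: the chosen route is longer but sets Ca and Cb by two independent elements, which fits the unsymmetrical target directly.

**Alternative 3: formaldehyde Prins cyclisation ended by hydration.**
- Disconnection: C4–C5 and Cb–O, back to the styrenyl homoallylic alcohol A6 with Ca and C3 already in place.
- Forward key step: under BF3·OEt2 the C2 hydroxyl and formaldehyde form an oxocarbenium ion, alkene carbon C4 attacks it to close the oxolane, and water captures the benzylic cation at Cb to give A5.
- In favour: it is convergent, needs no photochemistry, forms the ring and the Cb–O bond together, and should place the C3 and C4 substituents trans. No resolution is needed if A6 is made enantioselectively.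
- Against, for this target: Cb is created by water adding to a free, planar, strongly stabilised benzylic cation with no element that controls its face. The same cation can be intercepted by electron-rich ring A (six-membered ring closure to a tetralin) or can eliminate. The oxocarbenium ion of an electron-rich styrene is prone to oxonia-Cope rearrangement, which erases C3. The benzylic pivalate at Ca is itself ionisable under BF3·OEt2. A6 needs its own multistep asymmetric synthesis, and the benzyl ethers again end in hydrogenolysis.
- Comparison: in the chosen key step Cb is tied to C4 by a ring closure, so its configuration is not left to a free cation.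

Key step: step 2

## Route

Step 1
Reactants: 1 vanillin (4-hydroxy-3-methoxybenzaldehyde)
Product: 2 vanillin acetate (4-formyl-2-methoxyphenyl acetate)
Conditions: Ac2O, pyridine, DMAP (cat.), CH2Cl2, 0 °C → rt
Reagents that add atoms: acetic anhydride, CC(=O)OC(C)=O
Why: O-acylation of a phenol; the acetate weakens the para oxygen donor, which keeps the aldehyde photoreactive in step 2 and tempers the benzylic position at Cb in step 4.

Step 2
Reactants: 2 vanillin acetate; 3 furan
Product: 4 exo-6-(4-acetoxy-3-methoxyphenyl)-2,7-dioxabicyclo[3.2.0]hept-3-ene (racemate, drawn and carried on as the (1R,5S,6R) enantiomer)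
Conditions: hν (medium-pressure Hg lamp, Pyrex filter, λ > 300 nm), furan (solvent, large excess), Ar, 0 °C
Reagents that add atoms: none
Why: Excitation of the aldehyde of 2 and intersystem crossing give the n,π* triplet, whose electrophilic oxygen bonds to the α-carbon of furan (C5) because this gives the most stabilised triplet 1,4-biradical, an allyl radical over C4–C3–C2 next to O1 and a benzylic radical at Cb. After spin inversion the biradical collapses by Cb–C4 bond formation, which closes the oxetane (four-membered ring closure by radical recombination; the fusion to the five-membered ring can only be cis). The closest known reaction type is the Paternò–Büchi photocycloaddition of aromatic aldehydes to furan, a photochemical aldol equivalent. C5 and C4 are fixed relative to each other by the cis ring fusion, and Cb is fixed relative to C4 by the geometry in which the triplet biradical crosses to the singlet, which turns the aryl group to the convex (exo) side, away from the dihydrofuran ring. The step needs regioselectivity (oxygen to C5, carbon to C4), site selectivity (one furan double bond only) and exo selectivity: the first and third follow from the biradical pathway, the second from the large excess of furan, which outcompetes the enol ether of 4 for the excited aldehyde. The acetate keeps the reactive n,π* state accessible, and the Pyrex cut-off keeps light away from the aryl ester chromophore (photo-Fries shift). No enantiocontrol is expected, so 4 should form as a racemate.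

Step 3
Reactants: 4 exo-aryl oxetane–dihydrofuran photoadduct
Product: 6 (1R,2R,3S,5R)-pinanediol ester of the exo C3 boronic acid of the saturated bicycle 6-exo-aryl-2,7-dioxabicyclo[3.2.0]heptane (boron trans to Cb; core as drawn for 4), via catechol boronate 5 (not isolated)
Conditions: catecholborane, LiBH4 (5 mol %), THF, 0 °C → rt; then (1R,2R,3S,5R)-pinanediol, rt; separation of the diastereomers on Et3N-deactivated SiO2
Reagents that add atoms: catecholborane, B1Oc2ccccc2O1; (1R,2R,3S,5R)-pinanediol, C[C@@]1(O)[C@@H]2C[C@H](C[C@@H]1O)C2(C)C
Why: LiBH4-catalysed hydroboration with catecholborane follows the regiochemistry of borane, boron to C3 (β to O1) and hydrogen to the oxygen-bearing C2, and the reagent comes from the convex face, anti to the oxetane, so that C3–B is trans to Cb. Transesterification of catechol ester 5 with pinanediol is driven by the stability of the pinanediol ester and turns the racemate into two diastereomeric esters (same diol, mirror-image cores), which are separated. Ester 6 is the one built on the core drawn for 4 and fixes the absolute configuration of C3, C4 and Cb.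

Step 4
Reactants: 6 pinanediol boronate of the bicyclic oxetane acetal
Product: 7 (1R,2R,3S,5R)-pinanediol ester of [(3R,4R)-4-{(R)-(4-acetoxy-3-methoxyphenyl)(triethylsilyloxy)methyl}oxolan-3-yl]boronic acid
Conditions: Et3SiH (2 equiv), Et3SiOTf (10 mol %), CH2Cl2, −78 °C; Et3N quench
Reagents that add atoms: triethylsilane, CC[SiH](CC)CC
Why: Silyl triflate-catalysed reductive cleavage of an acetal by a trialkylsilane (ionic hydrogenation): the silyl cation binds the oxetane oxygen, the strained C5–O bond ionises to the five-membered oxocarbenium ion, hydride goes to C5 and the silyl group stays on the Cb oxygen. The acetoxy group makes ring B less electron-rich and so disfavours the competing ionisation of the benzylic Cb–O bond; Cb should keep its oxygen and configuration, and no new stereocentre forms.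

Step 5
Reactants: 7 aryl acetate
Product: 8 the corresponding phenol (4-hydroxy-3-methoxyphenyl on Cb; triethylsilyl ether and boronate unchanged)
Conditions: K2CO3 (0.2 equiv), MeOH, 0 °C
Reagents that add atoms: none
Why: Base-catalysed transesterification of an aryl acetate, much faster than attack on the hindered secondary triethylsilyl ether or on the pinanediol boronate; the ester must go before organolithium and Grignard reagents are used.

Step 6
Reactants: 8 phenol
Product: 9 the aryl tert-butyldimethylsilyl ether (4-(tert-butyldimethylsilyloxy)-3-methoxyphenyl on Cb)
Conditions: TBSCl, imidazole, DMF, rt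
Reagents that add atoms: tert-butyldimethylsilyl chloride, CC(C)(C)[Si](C)(C)Cl
Why: Silyl ether formation at a phenol; the group withstands LiCHCl2, ZnCl2 and the Grignard reagent and is removed together with the triethylsilyl group at the end.

Step 7
Reactants: 9 oxolan-3-yl boronic ester
Product: 11 (1R,2R,3S,5R)-pinanediol ester of the (R)-α-chloro boronic acid C3–CaHCl–B (C3 R, C4 R, Ca R, Cb R), via lithium dichloromethyl borate 10 (not isolated)
Conditions: CH2Cl2, n-BuLi, THF, −100 °C; then 9; then ZnCl2 (anhydrous), −100 °C → rt
Reagents that add atoms: dichloromethane (used as LiCHCl2), ClCCl
Why: Matteson homologation: LiCHCl2 adds to boron to give borate 10, and ZnCl2-assisted 1,2-migration of C3 from boron to carbon displaces one chloride with retention at C3. The pinanediol director decides which chloride leaves; on the established sense of induction of pinanediol esters the (1R,2R,3S,5R) diol should give the (R)-chloride at Ca, whose ranking Cl > C3 > B is the same as in simple alkyl cases.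

Step 8
Reactants: 12 4-bromo-2-methoxyphenol
Product: 13 (4-bromo-2-methoxyphenoxy)(tert-butyl)dimethylsilane
Conditions: TBSCl, imidazole, DMF, rt
Reagents that add atoms: tert-butyldimethylsilyl chloride, CC(C)(C)[Si](C)(C)Cl
Why: Silyl ether formation at a phenol, which masks the acidic proton before Mg insertion.

Step 9
Reactants: 11 α-chloro boronic ester; 13 silylated aryl bromide
Product: 16 (1R,2R,3S,5R)-pinanediol ester of the (S)-benzylic boronic acid C3–CaH(aryl ring A)–B (ring A as its tert-butyldimethylsilyl ether; C3 R, C4 R, Ca S, Cb R), via aryl Grignard reagent 14 (not isolated), via bromomagnesium aryl borate 15 (not isolated)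
Conditions: 13, Mg turnings (I2-activated), THF, 50 °C; then 11, THF, −78 °C → rt
Reagents that add atoms: none
Why: Second stage of the Matteson sequence: Grignard reagent 14, made by Mg insertion into 13, adds to boron, and in borate 15 the aryl group migrates to Ca and displaces chloride from the opposite side (stereospecific 1,2-metallate rearrangement). Inversion at Ca turns the (R)-chloride into the (S)-configured benzylic boronic ester.

Step 10
Reactants: 16 benzylic boronic ester
Product: 17 (S)-carbinol at Ca with both phenols as tert-butyldimethylsilyl ethers and Cb–OH as triethylsilyl ether (C3 R, C4 R, Ca S, Cb R)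
Conditions: H2O2 (30 % aq), NaOH (2 M aq), THF, 0 °C → rt
Reagents that add atoms: hydrogen peroxide, OO
Why: Oxidation of a C–B bond by basic peroxide (1,2-shift of Ca from boron to oxygen) proceeds with retention, so Ca–OH should be S. Partial loss of an aryl silyl ether under the basic conditions would be harmless because all silyl groups are removed next.

Step 11
Reactants: 17 tris-silyl ether
Product: 18 target, (S)-(4-hydroxy-3-methoxyphenyl)[(3R,4R)-4-{(R)-hydroxy(4-hydroxy-3-methoxyphenyl)methyl}oxolan-3-yl]methanol
Conditions: Bu4NF, AcOH, THF, 0 °C → rt
Reagents that add atoms: none
Why: Fluoride cleavage of silyl ethers; acetic acid buffers the phenoxides so that the para-hydroxybenzylic alcohols are not pushed towards quinone methides, and no acid strong enough to ionise Ca–OH or Cb–OH is present.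

## Compound list

1 | vanillin (4-hydroxy-3-methoxybenzaldehyde) | COc1cc(C=O)ccc1O | starting material
2 | vanillin acetate (4-formyl-2-methoxyphenyl acetate) | COc1cc(C=O)ccc1OC(C)=O | intermediate
3 | furan | c1ccoc1 | starting material
4 | exo-6-(4-acetoxy-3-methoxyphenyl)-2,7-dioxabicyclo[3.2.0]hept-3-ene, racemate, drawn as the (1R,5S,6R) enantiomer | COc1cc([C@@H]2O[C@H]3OC=C[C@@H]23)ccc1OC(C)=O | intermediate
5 | catechol boronate: 6-exo-aryl-2,7-dioxabicyclo[3.2.0]heptane with a 1,3,2-benzodioxaborol-2-yl group exo on oxolane C3, racemic, drawn in the series of 4 | COc1cc([C@@H]2O[C@H]3OC[C@H](B4Oc5ccccc5O4)[C@@H]23)ccc1OC(C)=O | intermediate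
6 | (1R,2R,3S,5R)-pinanediol ester of the same exo C3 boronic acid, core as drawn for 4 | COc1cc([C@@H]2O[C@H]3OC[C@H](B4O[C@H]5C[C@H]6C[C@H](C6(C)C)[C@@]5(C)O4)[C@@H]23)ccc1OC(C)=O | intermediate
7 | (1R,2R,3S,5R)-pinanediol ester of [(3R,4R)-4-{(R)-(4-acetoxy-3-methoxyphenyl)(triethylsilyloxy)methyl}oxolan-3-yl]boronic acid | CC(=O)Oc1ccc(cc1OC)[C@H](O[Si](CC)(CC)CC)[C@H]1COC[C@@H]1B1O[C@H]2C[C@H]3C[C@H](C3(C)C)[C@@]2(C)O1 | intermediate
8 | phenol from 7 (4-hydroxy-3-methoxyphenyl on Cb) | Oc1ccc(cc1OC)[C@H](O[Si](CC)(CC)CC)[C@H]1COC[C@@H]1B1O[C@H]2C[C@H]3C[C@H](C3(C)C)[C@@]2(C)O1 | intermediate
9 | aryl tert-butyldimethylsilyl ether of 8 | CC(C)(C)[Si](C)(C)Oc1ccc(cc1OC)[C@H](O[Si](CC)(CC)CC)[C@H]1COC[C@@H]1B1O[C@H]2C[C@H]3C[C@H](C3(C)C)[C@@]2(C)O1 | intermediate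
10 | lithium borate from 9 and LiCHCl2 (boron carries C3, CHCl2 and the two diol oxygens) | CC(C)(C)[Si](C)(C)Oc1ccc(cc1OC)[C@H](O[Si](CC)(CC)CC)[C@H]1COC[C@@H]1[B-]1(C(Cl)Cl)O[C@H]2C[C@H]3C[C@H](C3(C)C)[C@@]2(C)O1.[Li+] | intermediate
11 | (R)-α-chloro boronic ester C3–CaHCl–B(pinanediol) | CC(C)(C)[Si](C)(C)Oc1ccc(cc1OC)[C@H](O[Si](CC)(CC)CC)[C@H]1COC[C@@H]1[C@H](Cl)B1O[C@H]2C[C@H]3C[C@H](C3(C)C)[C@@]2(C)O1 | intermediate
12 | 4-bromo-2-methoxyphenol | COc1cc(Br)ccc1O | starting material
13 | (4-bromo-2-methoxyphenoxy)(tert-butyl)dimethylsilane | COc1cc(Br)ccc1O[Si](C)(C)C(C)(C)C | intermediate
14 | [4-(tert-butyldimethylsilyloxy)-3-methoxyphenyl]magnesium bromide | COc1cc([Mg]Br)ccc1O[Si](C)(C)C(C)(C)C | intermediate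
15 | bromomagnesium borate from 11 and 14 (boron carries Ca, aryl ring A and the two diol oxygens) | CC(C)(C)[Si](C)(C)Oc1ccc(cc1OC)[C@H](O[Si](CC)(CC)CC)[C@H]1COC[C@@H]1[C@H](Cl)[B-]1(c2ccc(O[Si](C)(C)C(C)(C)C)c(OC)c2)O[C@H]2C[C@H]3C[C@H](C3(C)C)[C@@]2(C)O1.[Mg+]Br | intermediate
16 | (S)-benzylic boronic ester C3–CaH(aryl ring A)–B(pinanediol) | CC(C)(C)[Si](C)(C)Oc1ccc(cc1OC)[C@H](O[Si](CC)(CC)CC)[C@H]1COC[C@@H]1[C@@H](c1ccc(O[Si](C)(C)C(C)(C)C)c(OC)c1)B1O[C@H]2C[C@H]3C[C@H](C3(C)C)[C@@]2(C)O1 | intermediate
17 | tris-silyl ether of the target with free (S)-Ca–OH | CC(C)(C)[Si](C)(C)Oc1ccc(cc1OC)[C@H](O[Si](CC)(CC)CC)[C@H]1COC[C@@H]1[C@H](O)c1ccc(O[Si](C)(C)C(C)(C)C)c(OC)c1 | intermediate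
18 | target CNP0157038.2 | COc1cc([C@@H](O)[C@H]2COC[C@@H]2[C@@H](O)c2ccc(O)c(OC)c2)ccc1O | target

## Step count and least certain steps

Total step count: 11. Longest linear sequence: 10 steps from 1 (steps 1–7 and 9–11); step 8 is a one-step side branch.

**Step 2 (key step).** The most likely failure is a slow photocycloaddition: the methoxy and acyloxy substituents bring the unreactive π,π* triplet close to the reactive n,π* triplet. Long irradiation then gives room to secondary photochemistry (acyl shift of the acetate, a second addition to the enol ether of 4) and to acid-induced opening of the oxetane acetal during isolation. The fallback sets out from 1. Triflation (Tf2O, pyridine) gives vanillin triflate F1, whose sulfonate is a stronger acceptor and cannot transfer an acyl group. Irradiation with 3 under the conditions of step 2 gives the triflate analogue of the photoadduct F2. Et4NOH in dioxane cleaves the aryl triflate to the phenolic photoadduct F3, and acetylation (Ac2O, pyridine) comes back to the route at 4.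

**Step 4.** The most likely failure is ionisation at the wrong bond: if the silyl cation opens the benzylic Cb–O bond instead of the acetal C5–O bond, hydride capture is irreversible and Cb loses its oxygen or its configuration. Elimination from the oxocarbenium ion to a dihydrofuran is a second loss path. The fallback sets out from 6 and separates ring opening from reduction. Thiophenol with a catalytic amount of pyridinium p-toluenesulfonate opens the oxetane acetal reversibly and the soft nucleophile selects the oxocarbenium ion, which gives the C5 phenylthio acetal with free Cb–OH F4. Radical desulfurisation (Bu3SnH, AIBN, toluene, 80 °C) gives the C5 methylene alcohol F5 without any cationic intermediate. Silylation (Et3SiCl, imidazole) comes back to the route at 7.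

**Step 3.** The most likely failure is poor separation of the two diastereomeric pinanediol esters, because the stereogenic units of the diol and of the bicyclic core are held apart by the trigonal boron and influence each other little. The fallback sets out from racemic 4, which is resolved by preparative chromatography on a chiral stationary phase before step 3. Only the enantiomer drawn as 4 then enters the hydroboration, ester 6 forms alone, and the route is rejoined at 6. This fallback makes no new compound (entry F0).

**Step 9.** The most likely failure is sluggish aryl transfer: borate formation at the boron of 11 is hindered by the branched C3, and the warming then needed opens other paths for the α-chloride (epimerisation at Ca by chloride exchange, migration of a diol oxygen). The fallback sets out from 11. Basic H2O2 oxidises the α-chloro boronic ester to the C3 aldehyde F6, because the chlorohydrin collapses. Grignard reagent 14 adds to F6 to give the carbinol as a mixture of Ca epimers F7. Dess–Martin periodinane gives the aryl ketone F8. Reduction with BH3·SMe2 and 2-methyl-CBS-oxazaborolidine (whichever enantiomer delivers the required Ca configuration), with the aryl group as the large substituent, should give the (S)-carbinol, and the route is rejoined at 17.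

**Step 7.** The most likely failure is incomplete insertion or eroded selectivity: the secondary, β-branched C3 migrates slowly, the long contact with chloride at room temperature can epimerise Ca, and the existing C3 and C4 centres may be mismatched with the director. While migration is slow, the ZnCl2-activated borate can also open the oxolane by β-elimination across B–C3–C2–O1. The fallback sets out from 9. The unsubstituted carbenoid LiCH2Cl (from BrCH2Cl and n-BuLi, −78 °C) is less hindered, rearranges without ZnCl2 and creates no stereocentre; it gives the homologated boronic ester C3–CH2–B F9. Basic H2O2 gives the primary alcohol F10, and Dess–Martin oxidation gives aldehyde F6. The sequence through the epimeric carbinols F7 and the aryl ketone F8 described for step 9 then comes back to the route at 17.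

## Further compounds

F1 | step 2 | 4-formyl-2-methoxyphenyl trifluoromethanesulfonate (vanillin triflate) | COc1cc(C=O)ccc1OS(=O)(=O)C(F)(F)F
F2 | step 2 | exo-6-[3-methoxy-4-(trifluoromethylsulfonyloxy)phenyl]-2,7-dioxabicyclo[3.2.0]hept-3-ene (racemic, drawn in the series of 4) | COc1cc([C@@H]2O[C@H]3OC=C[C@@H]23)ccc1OS(=O)(=O)C(F)(F)F
F3 | step 2 | exo-6-(4-hydroxy-3-methoxyphenyl)-2,7-dioxabicyclo[3.2.0]hept-3-ene (racemic, drawn in the series of 4) | COc1cc([C@@H]2O[C@H]3OC=C[C@@H]23)ccc1O
F4 | step 4 | pinanediol boronate with C5 phenylthio acetal (anomer mixture) and free Cb–OH, aryl acetate retained | CC(=O)Oc1ccc(cc1OC)[C@H](O)[C@H]1C(Sc2ccccc2)OC[C@@H]1B1O[C@H]2C[C@H]3C[C@H](C3(C)C)[C@@]2(C)O1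
F5 | step 4 | pinanediol boronate with C5 methylene and free Cb–OH, aryl acetate retained | CC(=O)Oc1ccc(cc1OC)[C@H](O)[C@H]1COC[C@@H]1B1O[C@H]2C[C@H]3C[C@H](C3(C)C)[C@@]2(C)O1
F0 | step 3 | none | none
F6 | step 9 | (3R,4R)-oxolane-3-carbaldehyde carrying the silylated Cb arm on C4 | CC(C)(C)[Si](C)(C)Oc1ccc(cc1OC)[C@H](O[Si](CC)(CC)CC)[C@H]1COC[C@@H]1C=O
F7 | step 9 | carbinol from F6 and 14, mixture of Ca epimers | CC(C)(C)[Si](C)(C)Oc1ccc(cc1OC)[C@H](O[Si](CC)(CC)CC)[C@H]1COC[C@@H]1C(O)c1ccc(O[Si](C)(C)C(C)(C)C)c(OC)c1
F8 | step 9 | aryl ketone at Ca | CC(C)(C)[Si](C)(C)Oc1ccc(cc1OC)[C@H](O[Si](CC)(CC)CC)[C@H]1COC[C@@H]1C(=O)c1ccc(O[Si](C)(C)C(C)(C)C)c(OC)c1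
F9 | step 7 | pinanediol ester of the homologated boronic acid C3–CH2–B | CC(C)(C)[Si](C)(C)Oc1ccc(cc1OC)[C@H](O[Si](CC)(CC)CC)[C@H]1COC[C@@H]1CB1O[C@H]2C[C@H]3C[C@H](C3(C)C)[C@@]2(C)O1
F10 | step 7 | primary alcohol C3–CH2OH | CC(C)(C)[Si](C)(C)Oc1ccc(cc1OC)[C@H](O[Si](CC)(CC)CC)[C@H]1COC[C@@H]1CO
A1 | alternative 1 | β-substituted γ-butyrolactone with C4 and the silylated Cb carbinol | O=C1C[C@H](CO1)[C@@H](O[Si](C)(C)C(C)(C)C)c1ccc(OCc2ccccc2)c(OC)c1
A2 | alternative 1 | 3-substituted cyclobutanone carrying the silylated Cb carbinol | O=C1CC(C1)[C@@H](O[Si](C)(C)C(C)(C)C)c1ccc(OCc2ccccc2)c(OC)c1
A3 | alternative 2 | bislactone of 8–8′ dehydrodiferulic acid (2,6-diaryl-3,7-dioxabicyclo[3.3.0]octane-4,8-dione), racemic, one enantiomer drawn | COc1cc([C@H]2OC(=O)[C@@H]3[C@@H](c4ccc(O)c(OC)c4)OC(=O)[C@H]23)ccc1O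
A4 | alternative 2 | ferulic acid | COc1cc(/C=C/C(=O)O)ccc1O
A5 | alternative 3 | oxolane with the Ca pivalate, the free Cb carbinol and benzyl-protected phenols | COc1cc([C@@H](OC(=O)C(C)(C)C)[C@H]2COC[C@@H]2[C@@H](O)c2ccc(OCc3ccccc3)c(OC)c2)ccc1OCc1ccccc1
A6 | alternative 3 | (E)-styrenyl homoallylic alcohol with the Ca pivalate and C3 set | COc1cc([C@@H](OC(=O)C(C)(C)C)[C@@H](CO)/C=C/c2ccc(OCc3ccccc3)c(OC)c2)ccc1OCc1ccccc1
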